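(The constants are those of an exercise.)

Do not read a yield off the charge ratio of a slurry: the clock can stop while the catalyst is still passing material.

| flask | starting material | solid reagent | free catalyst | time |
|---|---|---|---|---|
| Monday's | 0.25 M | 0.150 M | 0.25 mM | 8.0 min |
| Thursday's | 0.25 M | 0.200 M | 0.25 mM | 8.0 min |

    solid reagent ⇌ partner, rate k1*(cs1 - [partner]) while solid is left; crystals form when [partner] > cs1 (cs1 = 0.10 M, k1 = 0.021 s⁻¹)
    starting material + catalyst intermediate A → catalyst intermediate B (k2 = 19 L mol⁻¹ s⁻¹)
    partner + free catalyst → catalyst intermediate A (k3 = 88 L mol⁻¹ s⁻¹)
    catalyst intermediate B ⇌ free catalyst + product (K4 = 3.6 M, k4 = 6.0 s⁻¹)

- which of these there is most of at the end, counted by the starting material in it, Monday's (starting material / product / catalyst intermediate B)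
- which of these there is most of at the end, counted by the starting material in it, Thursday's (starting material / product / catalyst intermediate B)
- amount of the one of these that there is most of at the end, in percent of the starting material charged, Monday's
- amount of the one of these that there is most of at the end, in percent of the starting material charged, Thursday's

Start with the bench rule. Take the solid reagent as the limiting reagent, one of it per product, which gives a ceiling of 60.0% on Monday's and 80.0% on Thursday's. Then test the rule against the catalyst. Each catalyst turn costs three waits: free catalyst meeting partner, catalyst intermediate A meeting starting material, and catalyst intermediate B letting go of product. For the first round, take starting material as charged and partner at its solubility: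

wait per turn = 0.491 s, throughput = 0.509 mM s⁻¹

Over the run that would pass 0.244 M, more than Thursday's charge, so go round again. Dissolution must feed that throughput, which holds partner near 0.0757 M. If Thursday's charge were used up, starting material would average 0.150 M:

wait per turn = 0.668 s, throughput = 0.374 mM s⁻¹

Take off 47.6 s for the partner to build up:

reach = 0.162 M

The reach is the product the cycle can pass before the clock stops. Use it on Monday's too, as a low figure, since Monday's consumes less starting material. Charge over reach is 0.926 on Monday's and 1.24 on Thursday's, so by this reckoning the bench rule stands on Monday's and fails on Thursday's. My reckoning: product at 60.0% on Monday's, and product at 64.8% on Thursday's.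

The forecast named product on Monday's at 58% (55% to 60%) and product on Thursday's at 66% (61% to 71%), calling Thursday's “still limited by catalyst turnover”.

The simulation gives product at 58.3% on Monday's and product at 67.2% on Thursday's, both inside the forecast's ranges.

Monday's charge lies below the reach and Thursday's above it, and the difference in solid reagent is the main reason for the gap between the flasks: Thursday's with Monday's charge gives 58.3% instead of 67.2%. Now put the reach to the neighbour flask with 0.38 M of solid reagent, whose charge exceeds it. The reach comes to 64.8% of the starting material there, and that flask gives 68.9%, with 55% of its solid reagent still there, solid or dissolved.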